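**Conventions.** Unprimed locants refer to the flavanone (rings A and C), primed locants to ring B, doubly primed locants to the flavone chromenone and triply primed locants to its 4-methoxyphenyl ring. ArB stands for the 4-(benzyloxy)-3-[5,7-bis(benzyloxy)-2-(4-methoxyphenyl)-4-oxo-4H-chromen-8-yl]phenyl group.

## Analysis of the target

The target is a biflavonoid: a (2S)-5,7-dihydroxyflavanone (rings A and C, ring B on C2) is joined from C3' of ring B to C8'' of 5,7-dihydroxy-4'''-methoxyflavone (acacetin) through a biaryl bond with three ortho substituents. The only stereocentre is C2 of ring C; the biaryl axis carries no descriptor and is not treated as a fixed stereo element. C2 is benzylic, its aryl group is para-oxygenated, and it lies β to the C4 carbonyl with O1 as a phenoxide-type leaving group. Base therefore opens ring C to the chalcone and closes it again without control, and strong acid can ionise the C2–O1 bond. There are five phenols, two of them chelated to carbonyl groups, and one methyl ether that has to stay, so protecting groups must come off without base and without ether-cleaving conditions. The hard points are the regiochemistry at C8'' (C6'' is nearly as nucleophilic), the hindered aryl–aryl bond, and above all setting C2 as one enantiomer and keeping it. The strategy rests on one feature: O1, C2, C3, C4, C4a and C8a of ring C are the six atoms of a 2-aryl-2,3-dihydro-4H-pyran-4-one whose ring alkene is the C4a=C8a bond shared with ring A. The ring B aldehyde can thus supply C2 and O1 in an enantioselective hetero-Diels–Alder reaction with a four-carbon siloxydiene, and ring A can be grown on the C4a=C8a alkene afterwards.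

## Retrosynthetic reasoning

**17 to 16.** The last disconnection removes the three benzyl groups on O4', O5'' and O7''. Benzyl is chosen because the ethers must pass protic acid in step 6 and a silylating Lewis acid in step 8, where acetal protecting groups would be at risk. Hydrogenolysis is neutral, so C2 of 17 never meets base. The forward reaction must cleave three aryl benzyl ethers without reducing the C2''=C3'' bond, the C4 ketone or the benzylic C2–O1 bond.

**16 to 14 (through 15).** Ring A is opened at C4a–C5. C5 is traced back to the masked acyl carbon of the dioxinone in 14. On heating, the dioxinone unmasks acylketene 15, and C4a, the nucleophilic α-carbon of the vinylogous ester, closes onto the ketene carbon. The cut is made here because in 14 C8a is already an sp2 carbon bearing O1 and C8, that is, at the oxidation level of the arene. Ring closure and tautomerisation alone then give the resorcinol, with no oxidant and no base, and O1 is never placed β to a carbanion. Ring A arrives with both hydroxyl groups free.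

**14 to 10 and 12 (through 13).** The C8–C8a bond is cut next. In the forward direction the carbonyl-silylated form of 10 is an oxocarbenium ion that is electrophilic at C8a and is attacked by the terminal methylene of 12. The resulting silyl enol ether 13 is dehydrosilylated by divalent palladium, which puts the C4a=C8a double bond back. Making C8–C8a and C4a–C5 in a single cycloaddition after halogenation of C4a was weighed and set aside, for four reasons:
- A β-alkoxy enone is a poor dienophile for a thermally fragile bis-silyloxy diene.
- In a cis-fused adduct the hydrogen on C8a and the halogen on C4a are syn and that hydrogen is not acidic, so loss of hydrogen halide has no easy path.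
- A halogen between two carbonyl groups is an electrophilic halogen and is readily removed reductively.
- Once C4a carries hydrogen, O1 is expelled from C8a irreversibly and ring C is lost.

The stepwise sequence forms the same two bonds with the same polarity and keeps the same oxygen pattern (C5 and C7).

**12 to 11.** Compound 12 is the silyl dienol ether of commercial 11, an acetoacetate equivalent that reacts at its γ-carbon and keeps the acyl carbon masked until step 9.

**10 to 7 and 8 (key disconnection).** Ring C is cut at C2–C3 and O1–C8a. This returns aldehyde 7, whose carbonyl carbon and oxygen become C2 and O1, and diene 8, which supplies C3, C4, C4a and C8a. The cut is placed here because the C2–O1 bond is then the old C=O bond and is never made or broken at the stereocentre. The configuration is set by a chiral titanium Lewis acid on a prochiral aldehyde, and no chalcone stage exists at which it could be lost. The forward reaction must differentiate the aldehyde faces and must leave the flavone carbonyl alone.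

**7 to 3 and 6.** The biaryl bond C3'–C8'' is cut into an aryl iodide and an aryl boronate. The boron is placed on the small ring B partner, which is easy to borylate; the hindered, electron-rich flavone carries the iodide. The forward reaction is a palladium-catalysed coupling that has to form a biaryl with three ortho substituents.

**3 to 1, and 6 to 4.** Compound 3 comes from commercial acacetin 1 by benzylation to 2 and electrophilic iodination at C8''. Compound 6 comes from commercial 4 by benzylation to 5 and borylation. The whole flavone half is bought, so the route spends its steps on the biaryl bond, on C2 and on ring A.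

## Alternatives that were turned down

**Alternative 1: Danheiser benzannulation of flavone ring A.** Flavone ring A is disconnected at C8''–C8a'' and C6''–C7'', so the hindered biaryl bond is never made by cross-coupling; the ring B carbon already sits on an alkyne. In the forward key step 3-ethoxycyclobut-2-en-1-one A1 is heated with the ring B siloxyalkyne A2. A vinylketene adds to the alkyne, the cyclobutenone opens, and a 6π closure gives the phenol A3.
- For: the regiochemistry is fixed by the mechanism, with the aryl group flanked by the free hydroxyl and the silyloxy group. There is no C6''/C8'' question, no palladium, and the three oxygens are differentiated. On certainty of regiochemistry at C8'' this is stronger than the chosen route, which relies on the electronic and steric preference of an iodination.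
- Against: A3 is only a trioxygenated biaryl. Flavone ring C and the methoxyphenyl ring must still be built, which requires acylation at C4a'' in competition with C6''. The ethyl ether must later be cleaved while the 4'''-methyl ether stays. A2 needs a multistep ynolate preparation. C2 is not addressed at all.
- Comparison: the chosen route buys the complete flavone and reaches the coupled aldehyde 7 in five simple steps, in exchange for one regiochemical assumption that can be checked at compound 3.

**Alternative 2: three-component carbonylative annulation of the flavone pyranone.** Flavone ring C is disconnected at C4a''–C4'', C4''–C3'' and O1''–C2''. In the forward key step the iodoresorcinol A4, 4-ethynylanisole A5 and a carbonylating atmosphere react under a palladium–phosphine catalyst in a secondary amine. Acyl-palladium formation, alkynylation and 6-endo addition of the phenol give the flavone A6.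
- For: three bonds and the methoxyphenyl ring are delivered in one step, and the aldehyde for C2 is already present. In convergence at this one step it is stronger than the chosen route.
- Against: A4 is a hexasubstituted arene that itself requires the same hindered biaryl coupling and a regioselective iodination between an ether and a phenol, so the two hard problems are moved, not solved. Oxidative addition into that crowded, electron-rich C–I bond is slow, which favours alkynylation without carbonyl insertion and five-membered ring closure. A6 carries a 5''-methyl ether that must be removed selectively later.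
- Comparison: the chosen route solves the biaryl problem once, on a bought flavone, and needs no late differentiation of two methyl ethers.

**Alternative 3: Friedel–Crafts closure of an enantiopure β-aryloxy acid.** Ring C of the flavanone is disconnected at C4–C4a. In the forward key step the (S)-acid A7 is turned into its acid chloride under neutral conditions and cyclised with a buffered zinc Lewis acid onto the symmetric trioxygenated aryl ether, giving the penta-O-benzyl compound A8.
- For: ring A is bought, the two ortho positions are equivalent, the ring closure is a classical reaction type, and A8 is one hydrogenolysis from the target. In step count after the stereocentre, and in precedent for the ring closure, this alternative is stronger than the chosen route, which spends three steps and one new method on ring A.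
- Against: the stereocentre has to be made as a para-oxygenated benzylic aryl ether, by a substitution that is prone to ionisation and elimination. A7 and its acid chloride are β-aryloxy carbonyl compounds with a good leaving group, so β-elimination of the phenol and Lewis-acid ionisation of the C2–O bond can both destroy or racemise C2 in the very step that closes the ring.
- Comparison: the chosen route sets C2 catalytically on an aldehyde, never forms the C2–O1 bond at the stereocentre, and closes ring A thermally under neutral conditions.

Key step: step 6

**Remarks on the chemistry.**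
- The C3'–C8'' axis is taken to equilibrate in the target; benzylated intermediates may show slowly interconverting rotamers, which is of no consequence.
- (S)-BINOL is assumed to direct the diene to the Si face of the aldehyde, as in related titanium–BINOL carbonyl additions. The sense is to be confirmed on the first batch and the (R)-ligand used if it proves opposite.

## Route

Step 1
Reactants: 1 acacetin
Product: 2 5,7-bis(benzyloxy)-2-(4-methoxyphenyl)-4H-chromen-4-one
Conditions: BnBr, K2CO3, DMF, 80 °C
Reagents that add atoms: benzyl bromide, BrCc1ccccc1
Why: Williamson etherification of both phenols; the chelated 5-hydroxyl is slow, hence excess reagent and heat.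

Step 2
Reactants: 2 5,7-bis(benzyloxy)-2-(4-methoxyphenyl)-4H-chromen-4-one
Product: 3 5,7-bis(benzyloxy)-8-iodo-2-(4-methoxyphenyl)-4H-chromen-4-one
Conditions: N-iodosuccinimide, CF3CO2H (cat.), MeCN/CH2Cl2, 0 °C to rt, dark
Reagents that add atoms: N-iodosuccinimide, O=C1CCC(=O)N1I
Why: Electrophilic aromatic iodination of the doubly activated ring; in fully alkylated 5,7-dioxygenated flavones C8'' (para to O5'', flanked by one ether and the ring oxygen) should react before C6'' (flanked by two benzyloxy groups), and the regiochemistry is to be confirmed by long-range NMR correlation before step 5.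

Step 3
Reactants: 4 3-bromo-4-hydroxybenzaldehyde
Product: 5 4-(benzyloxy)-3-bromobenzaldehyde
Conditions: BnBr, K2CO3, DMF, rt
Reagents that add atoms: benzyl bromide, BrCc1ccccc1
Why: Williamson etherification of an acidic para-formyl phenol; the aldehyde is inert to carbonate.

Step 4
Reactants: 5 4-(benzyloxy)-3-bromobenzaldehyde
Product: 6 4-(benzyloxy)-3-(4,4,5,5-tetramethyl-1,3,2-dioxaborolan-2-yl)benzaldehyde
Conditions: B2pin2, PdCl2(dppf) (cat.), KOAc, 1,4-dioxane, 90 °C
Reagents that add atoms: bis(pinacolato)diboron, CC1(C)OB(OC1(C)C)B1OC(C)(C)C(C)(C)O1
Why: Miyaura borylation of an unhindered aryl bromide; acetate as base avoids biaryl formation and the aldehyde is tolerated.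

Step 5
Reactants: 3 5,7-bis(benzyloxy)-8-iodo-2-(4-methoxyphenyl)-4H-chromen-4-one; 6 4-(benzyloxy)-3-(4,4,5,5-tetramethyl-1,3,2-dioxaborolan-2-yl)benzaldehyde
Product: 7 4-(benzyloxy)-3-[5,7-bis(benzyloxy)-2-(4-methoxyphenyl)-4-oxo-4H-chromen-8-yl]benzaldehyde (ArB–CHO)
Conditions: Pd(OAc)2 (cat.), SPhos, K3PO4, toluene/H2O, 90 °C
Reagents that add atoms: none
Why: Suzuki–Miyaura coupling; a bulky electron-rich biarylphosphine is chosen because the biaryl carries three ortho substituents, and the iodide is placed on the hindered partner so that oxidative addition is fast.

Step 6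
Reactants: 7 ArB–CHO; 8 (E)-1-methoxy-3-(trimethylsilyloxy)buta-1,3-diene
Product: 10 (S)-2-ArB-2,3-dihydro-4H-pyran-4-one, via silyl aldol adduct 9 (not isolated)
Conditions: Ti(OiPr)4 (20 mol%), (S)-BINOL (40 mol%), 4 Å molecular sieves, Et2O/CH2Cl2, −20 °C; then CF3CO2H, CH2Cl2, 0 °C, brief
Reagents that add atoms: none
Why: The aldehyde oxygen of 7 binds the binaphtholate complex of tetravalent titanium, and the unsubstituted terminus of 8 (the future C3) attacks the carbonyl carbon, either in concert with O–C bonding or, more likely with this catalyst, as a Mukaiyama aldol addition that leaves the open adduct 9. CF3CO2H then frees the C2 oxygen, which adds to the β-carbon of the methoxy enone in a 6-endo-trig closure followed by loss of methanol; this makes O1–C8a and closes ring C. The closest known reaction type is the titanium–BINOL-catalysed hetero-Diels–Alder (aldol–cyclisation) reaction of aromatic aldehydes with this diene to 2-aryl-2,3-dihydropyran-4-ones. The single new stereocentre, C2, is controlled by the ligand: (S)-BINOL is expected to leave the Si face open, which gives (2S). The C2–O1 bond is the former carbonyl bond, so the acid cyclisation cannot erode the configuration. The step needs chemoselectivity for the aldehyde over the flavone carbonyl, which is secured because a vinylogous ester carbonyl inside an aromatic pyranone is not attacked by a silyl dienol ether under these conditions. It also needs protecting groups that survive the acid, which is why benzyl ethers are used. The para-benzyloxy group lowers the electrophilicity of the aldehyde, so a high catalyst loading is planned.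

Step 7
Reactants: 11 2,2,6-trimethyl-4H-1,3-dioxin-4-one
Product: 12 2,2-dimethyl-6-methylidene-4-(trimethylsilyloxy)-6H-1,3-dioxine
Conditions: LiN(iPr)2, Me3SiCl, THF, −78 °C; distilled
Reagents that add atoms: chlorotrimethylsilane, C[Si](C)(C)Cl
Why: γ-Deprotonation of the vinylogous ester and O-silylation of the dienolate give the known cross-conjugated silyl dienol ether.

Step 8
Reactants: 10 (S)-2-ArB-2,3-dihydro-4H-pyran-4-one; 12 2,2-dimethyl-6-methylidene-4-(trimethylsilyloxy)-6H-1,3-dioxine
Product: 14 (S)-2-ArB-6-[(2,2-dimethyl-4-oxo-4H-1,3-dioxin-6-yl)methyl]-2,3-dihydro-4H-pyran-4-one, via trimethylsilyl enol ether 13 (not isolated)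
Conditions: Me3SiOTf (2.2 equiv), CH2Cl2, −78 °C, then Et3N; crude 13, Pd(OAc)2 (1.1 equiv), MeCN, rt
Reagents that add atoms: none
Why: Vinylogous Mukaiyama–Michael addition: O-silylation of 10 gives a 4-silyloxy oxocarbenium ion that the exocyclic methylene of 12 attacks at C8a (axially, trans to ArB, though this centre becomes sp2 again), while the silylated flavone is a fully substituted, aryl-stabilised cation and is not attacked; Saegusa–Ito dehydrosilylation of 13 by divalent palladium then restores the C4a=C8a bond by β-hydride loss from C8a.

Step 9
Reactants: 14 (S)-2-ArB-6-[(2,2-dimethyl-4-oxo-4H-1,3-dioxin-6-yl)methyl]-2,3-dihydro-4H-pyran-4-one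
Product: 16 (2S)-2-ArB-5,7-dihydroxy-2,3-dihydro-4H-chromen-4-one, via acylketene 15 (not isolated)
Conditions: toluene (high dilution, dry), 110 °C
Reagents that add atoms: none
Why: Proposed new method: retro-[4+2] loss of acetone from the dioxinone, which is known at this temperature, gives acylketene 15; enolisation of its ketone towards C8 produces a dienylketene whose 6π electrocyclisation joins the ketene carbon C5 to C4a (equivalently, the enol-ether carbon C4a acylates the ketene), and tautomerisation gives the resorcinol with oxygen on C5 and C7; the closest known reaction types are the capture of dioxinone-derived acylketenes by enols to 4-hydroxy-2-pyranones and the dienylketene electrocyclisation that ends a Danheiser benzannulation; O-capture is not possible here because the oxygen on C8a is the alkylated O1, and C2 is untouched under neutral thermal conditions.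

Step 10
Reactants: 16 (2S)-2-ArB-5,7-dihydroxy-2,3-dihydro-4H-chromen-4-one
Product: 17 2,3-dihydropodocarpusflavone A
Conditions: H2 (1 atm), Pd/C, THF/MeOH, rt
Reagents that add atoms: none
Why: Hydrogenolysis of three aryl benzyl ethers under neutral conditions; aryl benzyl ethers should cleave well before the conjugated flavone alkene, the chelated ketone or the C2–O1 bond react, and no base touches C2.

## Compound list

1 | acacetin (5,7-dihydroxy-2-(4-methoxyphenyl)-4H-chromen-4-one) | COc1ccc(cc1)-c1cc(=O)c2c(O)cc(O)cc2o1 | starting material
2 | 5,7-bis(benzyloxy)-2-(4-methoxyphenyl)-4H-chromen-4-one | COc1ccc(cc1)-c1cc(=O)c2c(OCc3ccccc3)cc(OCc3ccccc3)cc2o1 | intermediate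
3 | 5,7-bis(benzyloxy)-8-iodo-2-(4-methoxyphenyl)-4H-chromen-4-one | COc1ccc(cc1)-c1cc(=O)c2c(OCc3ccccc3)cc(OCc3ccccc3)c(I)c2o1 | intermediate
4 | 3-bromo-4-hydroxybenzaldehyde | O=Cc1ccc(O)c(Br)c1 | starting material
5 | 4-(benzyloxy)-3-bromobenzaldehyde | O=Cc1ccc(OCc2ccccc2)c(Br)c1 | intermediate
6 | 4-(benzyloxy)-3-(4,4,5,5-tetramethyl-1,3,2-dioxaborolan-2-yl)benzaldehyde | O=Cc1ccc(OCc2ccccc2)c(c1)B1OC(C)(C)C(C)(C)O1 | intermediate
7 | 4-(benzyloxy)-3-[5,7-bis(benzyloxy)-2-(4-methoxyphenyl)-4-oxo-4H-chromen-8-yl]benzaldehyde (ArB–CHO) | COc1ccc(cc1)-c1cc(=O)c2c(OCc3ccccc3)cc(OCc3ccccc3)c(-c3cc(C=O)ccc3OCc3ccccc3)c2o1 | intermediate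
8 | (E)-1-methoxy-3-(trimethylsilyloxy)buta-1,3-diene | CO/C=C/C(=C)O[Si](C)(C)C | starting material
9 | (S,E)-5-ArB-1-methoxy-5-(trimethylsilyloxy)pent-1-en-3-one | COc1ccc(cc1)-c1cc(=O)c2c(OCc3ccccc3)cc(OCc3ccccc3)c(-c3cc([C@H](CC(=O)/C=C/OC)O[Si](C)(C)C)ccc3OCc3ccccc3)c2o1 | intermediate (not isolated)
10 | (S)-2-ArB-2,3-dihydro-4H-pyran-4-one | COc1ccc(cc1)-c1cc(=O)c2c(OCc3ccccc3)cc(OCc3ccccc3)c(-c3cc([C@@H]4CC(=O)C=CO4)ccc3OCc3ccccc3)c2o1 | intermediate
11 | 2,2,6-trimethyl-4H-1,3-dioxin-4-one | CC1=CC(=O)OC(C)(C)O1 | starting material
12 | 2,2-dimethyl-6-methylidene-4-(trimethylsilyloxy)-6H-1,3-dioxine | C=C1C=C(O[Si](C)(C)C)OC(C)(C)O1 | intermediate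
13 | (2S,6R)-2-ArB-6-[(2,2-dimethyl-4-oxo-4H-1,3-dioxin-6-yl)methyl]-4-(trimethylsilyloxy)-3,6-dihydro-2H-pyran (expected 2,6-trans isomer; the C6 epimer serves equally) | COc1ccc(cc1)-c1cc(=O)c2c(OCc3ccccc3)cc(OCc3ccccc3)c(-c3cc([C@@H]4CC(O[Si](C)(C)C)=C[C@@H](CC5=CC(=O)OC(C)(C)O5)O4)ccc3OCc3ccccc3)c2o1 | intermediate (not isolated)
14 | (S)-2-ArB-6-[(2,2-dimethyl-4-oxo-4H-1,3-dioxin-6-yl)methyl]-2,3-dihydro-4H-pyran-4-one | COc1ccc(cc1)-c1cc(=O)c2c(OCc3ccccc3)cc(OCc3ccccc3)c(-c3cc([C@@H]4CC(=O)C=C(CC5=CC(=O)OC(C)(C)O5)O4)ccc3OCc3ccccc3)c2o1 | intermediate
15 | 4-[(S)-2-ArB-4-oxo-3,4-dihydro-2H-pyran-6-yl]-3-oxobut-1-en-1-one (acylketene) | COc1ccc(cc1)-c1cc(=O)c2c(OCc3ccccc3)cc(OCc3ccccc3)c(-c3cc([C@@H]4CC(=O)C=C(CC(=O)C=C=O)O4)ccc3OCc3ccccc3)c2o1 | intermediate (not isolated)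
16 | (2S)-2-ArB-5,7-dihydroxy-2,3-dihydro-4H-chromen-4-one (4',5'',7''-tri-O-benzyl-2,3-dihydropodocarpusflavone A) | COc1ccc(cc1)-c1cc(=O)c2c(OCc3ccccc3)cc(OCc3ccccc3)c(-c3cc([C@@H]4CC(=O)c5c(O)cc(O)cc5O4)ccc3OCc3ccccc3)c2o1 | intermediate
17 | 2,3-dihydropodocarpusflavone A | COc1ccc(-c2cc(=O)c3c(O)cc(O)c(-c4cc([C@@H]5CC(=O)c6c(O)cc(O)cc6O5)ccc4O)c3o2)cc1 | target

## Step count and least certain steps

Total step count: 10. Longest linear sequence: 7 steps (1, 2, 5, 6, 8, 9, 10).

**Step 9 (proposed new method).** The acylketene may be consumed by processes faster than ring closure: dimerisation, capture by traces of water followed by decarboxylation, or acylation of the phenols of product already formed. The closure itself could also be slow if the enol geometry needed for the electrocyclisation is poorly populated. High dilution and dry solvent address the first group.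
Fallback, from 14 back to 16: 14 would be heated in toluene containing methanol, which captures the acylketene as methyl 4-[(S)-2-ArB-4-oxo-3,4-dihydro-2H-pyran-6-yl]-3-oxobutanoate F1, a standard ketene trapping. F1 would then be closed by an anionic Claisen condensation with Mg(OMe)2 in methanol at 0 °C. The dienolate formed by removal of a C8 proton attacks the ester carbon through C4a, which is the known phloroglucinol-forming cyclisation of 3,5,7-tricarbonyl esters, and tautomerisation gives 16. This trades the neutral closure for a base, so the configuration at C2 would have to be checked afterwards.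

**Step 6 (key step).** Poor facial selectivity or low conversion is the main concern. The aldehyde is deactivated by the para-benzyloxy group, and the Lewis-basic flavone carbonyl can bind the titanium catalyst and favour an uncatalysed, unselective background addition. The acid cyclisation could also ionise the para-oxygenated benzylic C2–O bond if it is prolonged.
Fallback, from 7 back to 10: a reagent-controlled boron aldol reaction. The enol borinate of (E)-4-methoxybut-3-en-2-one, made with the enantiomer of Ipc2BCl that attacks the Si face and iPr2NEt in Et2O at −78 °C, would add to 7 to give (S,E)-5-ArB-5-hydroxy-1-methoxypent-1-en-3-one F2. Brief CF3CO2H treatment would cyclise F2 to 10 by the same oxa-Michael closure and loss of methanol.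

**Step 8.** Two processes can fail. In the first half the silyl triflate is held by the flavone carbonyl, the dienol ether is only moderately nucleophilic, and reversible opening of the activated ring at the benzylic C2–O1 bond would erode the configuration. In the second half, protodesilylation of 13 or β-alkoxide loss from the palladium enolate would compete with β-hydride loss.
Fallback, from 13 (as generated in the flask) back to 14: the silyl enol ether would be selenenylated with PhSeCl at −78 °C to give (2S,5R,6R)-2-ArB-6-[(2,2-dimethyl-4-oxo-4H-1,3-dioxin-6-yl)methyl]-5-(phenylselanyl)oxan-4-one F3 (expected isomer; the configurations at C5 and C6 are of no consequence). Oxidation with H2O2 and pyridine in CH2Cl2 at 0 °C would give the selenoxide, whose syn elimination towards C6 of the pyranone ring, the only position with a β-hydrogen, returns 14 without palladium.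

**Step 5.** Protodeboronation of the ortho-alkoxy boronate and reductive loss of iodide can outrun transmetalation on the crowded palladium centre.
Fallback, from 5 and 3 back to 7: bromide 5 would be converted with hexamethylditin and Pd(PPh3)4 into 4-(benzyloxy)-3-(trimethylstannyl)benzaldehyde F4. F4 would be joined to 3 in a Stille coupling with Pd(PPh3)4, CuI and CsF in DMF, which needs no aqueous base and has no protodeboronation pathway.

**Step 10.** Over-reduction is possible: saturation of the C2''=C3'' bond, or hydrogenolysis of the benzylic C2–O1 bond to a ring-opened product.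
Fallback, from 16 back to 17: Lewis-acid debenzylation with BCl3 and pentamethylbenzene as cation scavenger in CH2Cl2 at −78 °C. This involves no hydrogen, leaves the methyl ether intact at that temperature, and makes no new isolated compound (F0).

## Further compounds

F1 | step 9 | methyl 4-[(S)-2-ArB-4-oxo-3,4-dihydro-2H-pyran-6-yl]-3-oxobutanoate | COc1ccc(cc1)-c1cc(=O)c2c(OCc3ccccc3)cc(OCc3ccccc3)c(-c3cc([C@@H]4CC(=O)C=C(CC(=O)CC(=O)OC)O4)ccc3OCc3ccccc3)c2o1
F2 | step 6 | (S,E)-5-ArB-5-hydroxy-1-methoxypent-1-en-3-one | COc1ccc(cc1)-c1cc(=O)c2c(OCc3ccccc3)cc(OCc3ccccc3)c(-c3cc([C@H](CC(=O)/C=C/OC)O)ccc3OCc3ccccc3)c2o1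
F3 | step 8 | (2S,5R,6R)-2-ArB-6-[(2,2-dimethyl-4-oxo-4H-1,3-dioxin-6-yl)methyl]-5-(phenylselanyl)oxan-4-one | COc1ccc(cc1)-c1cc(=O)c2c(OCc3ccccc3)cc(OCc3ccccc3)c(-c3cc([C@@H]4CC(=O)[C@H]([Se]c5ccccc5)[C@@H](CC5=CC(=O)OC(C)(C)O5)O4)ccc3OCc3ccccc3)c2o1
F4 | step 5 | 4-(benzyloxy)-3-(trimethylstannyl)benzaldehyde | O=Cc1ccc(OCc2ccccc2)c(c1)[Sn](C)(C)C
F0 | step 10 | none | none
A1 | alternative 1 | 3-ethoxycyclobut-2-en-1-one | CCOC1=CC(=O)C1
A2 | alternative 1 | {[2-(benzyloxy)-5-(1,3-dioxolan-2-yl)phenyl]ethynyloxy}triisopropylsilane | CC(C)[Si](OC#Cc1cc(ccc1OCc1ccccc1)C1OCCO1)(C(C)C)C(C)C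
A3 | alternative 1 | 2-[2-(benzyloxy)-5-(1,3-dioxolan-2-yl)phenyl]-5-ethoxy-3-(triisopropylsilyloxy)phenol | CCOc1cc(O)c(-c2cc(C3OCCO3)ccc2OCc2ccccc2)c(O[Si](C(C)C)(C(C)C)C(C)C)c1
A4 | alternative 2 | 4-(benzyloxy)-3-(2,6-dihydroxy-3-iodo-4-methoxyphenyl)benzaldehyde | COc1cc(O)c(-c2cc(C=O)ccc2OCc2ccccc2)c(O)c1I
A5 | alternative 2 | 4-ethynylanisole | COc1ccc(C#C)cc1
A6 | alternative 2 | 8-(2-benzyloxy-5-formylphenyl)-7-hydroxy-5-methoxy-2-(4-methoxyphenyl)chromen-4-one | COc1ccc(-c2cc(=O)c3c(OC)cc(O)c(-c4cc(C=O)ccc4OCc4ccccc4)c3o2)cc1
A7 | alternative 3 | (S)-3-{4-(benzyloxy)-3-[5,7-bis(benzyloxy)-2-(4-methoxyphenyl)-4-oxo-4H-chromen-8-yl]phenyl}-3-[3,5-bis(benzyloxy)phenoxy]propanoic acid | OC(=O)C[C@H](Oc1cc(OCc2ccccc2)cc(OCc2ccccc2)c1)c1ccc(OCc2ccccc2)c(c1)-c1c(OCc2ccccc2)cc(OCc2ccccc2)c2c1oc(cc2=O)-c1ccc(OC)cc1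
A8 | alternative 3 | penta-O-benzyl-(2S)-2,3-dihydropodocarpusflavone A | COc1ccc(-c2cc(=O)c3c(OCc4ccccc4)cc(OCc4ccccc4)c(-c4cc([C@@H]5CC(=O)c6c(OCc7ccccc7)cc(OCc7ccccc7)cc6O5)ccc4OCc4ccccc4)c3o2)cc1
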